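The blue run began more slowly than the violet run, 0.00428 M/s against 0.00528 M/s over the first 25 s. Yet at 120 s you read 0.344 M in blue and 0.336 M in violet, which is level within the scatter of 0.01 M. So I keep a ledger of the starting material, the limiting reagent, and look for where target goes.

| setting | violet | ochre | blue | amber |
|---|---|---|---|---|
| starting material | 0.800 M | 0.400 M | 0.800 M | 0.800 M |
| partner | 2.00 M | 1.60 M | 1.00 M | 2.00 M |
| catalyst | 0.0640 M | 0.0640 M | 0.0640 M | 0.0130 M |
| time |  |  |  | 120 s |

| violet run: time / s | violet run: [target] / M | ochre run: time / s | ochre run: [target] / M | blue run: time / s | blue run: [target] / M |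
|---|---|---|---|---|---|
| 4.3 | 0.013 | 4.3 | 0.013 | 4.3 | 0.019 |
| 13 | 0.051 | 13 | 0.063 | 13 | 0.057 |
| 25 | 0.132 | 25 | 0.088 | 25 | 0.107 |
| 40 | 0.181 | 40 | 0.155 | 40 | 0.144 |
| 57 | 0.218 | 57 | 0.174 | 57 | 0.223 |
| 76 | 0.272 | 76 | 0.195 | 76 | 0.254 |
| 97 | 0.319 | 97 | 0.193 | 97 | 0.302 |
| 120 | 0.336 | 120 | 0.213 | 120 | 0.344 |

(each reading ± 0.01 M)

- Overall: starting material + partner -> target, with catalyst as catalyst.
- Constant volume, constant temperature.
- Bound and free are read together.
- An order is taken over about fifteen percent of the charge, up and down.

- apparent order in [starting material] of the starting rate, round the charge of the violet run (the rate where two percent of its starting material have turned into target) (one fixed amount of target, the same in the runs compared)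
- apparent order in [partner] of the starting rate, round the charge of the violet run (the rate where two percent of its starting material have turned into target)
- target in the amber run at 120 s, as a share of the starting material charged

1. Income: I take the violet early rate, 0.00528 M/s, as what the violet run goes on making.

2. Balance: from 40 s to 120 s, violet [target] rises by just 0.00194 M/s around a level of 0.259 M. I book the gap of 0.00334 M/s as target leaving.

3. Level over gap gives 77.3 s, the target's lifetime: the average time a newly made target stays target in the violet run, read as a pseudo-first-order loss.

4. The same sums on blue give 0.00250 M/s, 0.244 M and a lifetime of 137 s. That is about twice the violet figure at half the partner, so I read the loss as a step with partner.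

5. Amber has violet's starting material and partner but less catalyst, 0.0130 M against 0.0640 M, so I keep the violet lifetime and scale the income with catalyst to 0.00107 M/s. In the amber run, making and loss would balance at rate times lifetime, 0.0829 M, and 120 s reaches 78.8 % of that level.

6. The amber books for 0.800 M: kept as target 0.0654 M, passed on 0.0630 M, unturned 0.672 M. That makes my figure 8.17 % of the charge.

The forecast gives orders of 0.1 in starting material and 0 in partner, and 13.7 % for amber, higher than mine. Its ground for the slowing is different: “That pattern suggests target competing with starting material for the catalyst.”

The flask gives orders of 0.15 and 0.23, and 9.51 % for amber.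

    catalyst + starting material ⇌ catalyst-substrate complex, settled at all times (1.260 /M)
    catalyst-substrate complex + partner ⇌ ternary complex, settled at all times (3.240 /M)
    ternary complex → target + catalyst (0.1260 /s)
    target + partner → side product (0.006630 /M/s)

In the amber run, the ternary complex gave target throughout the 120 s, which is 1.55 lifetimes of 77.3 s, while target went on with partner to side product. In the blue run, with a lifetime of 137 s, the same reckoning puts target at a quarter of the charge at 57.1 s, and the flask got there at 52.5 s.

The numbers in the tables stem from a simulated flask with constants of no real substance, and the scatter is random.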